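**Target.** 23 is (2R,5R,9R,10R,13Z)-16-acetoxy-2-methoxy-ent-labda-8(17),13-dien-15-oic acid: a trans-decalin with axial C10 methyl, equatorial C2 methoxy, equatorial C9 side chain, exocyclic C8=C17 alkene, and CO2H cis to CH2OAc. Atom labels C1–C20 below are labdane numbers.

**Retrosynthetic overview**
1. 23 ⇒ chloroethyl decalin 18 + propargyl alcohol + CO2 + Ac2O: Grignard anti-carbomagnesiation and carboxylation make C12–C13 and C14–C15 and fix the Z-enoic acid.
2. 18 ⇒ acyclic triene chloride 17 (key step): cobalt-hydride-initiated radical bicycloisomerisation. C4–C5 closes ring A first, C9–C10 closes ring B second; the C2 methoxy stereocentre sets C5, C9 and C10; termination leaves the exocyclic alkene.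
3. 17 ⇒ alkyne 7 + methyl vinyl ketone + ethylene oxide: two zirconium-catalysed methylaluminations set both E-trisubstituted alkenes.
4. 7 ⇒ (R)-epichlorohydrin + isopropenylmagnesium bromide + lithium acetylide + MeI; the only stereocentre is bought.

Assumption: metal salts that differ from a listed compound only by loss of a proton (alkoxides, enolates, acetylides, carboxylates) are counted with that compound and not numbered separately.

**Route**

Step 1
Reactants: 1 (R)-epichlorohydrin; 2 isopropenylmagnesium bromide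
Product: 3 (R)-1-chloro-4-methylpent-4-en-2-ol
Conditions: CuI (copper iodide, 10 mol%), THF, −40 → −20 °C; then 1 M HCl
Reagents that add atoms: none
Why: Copper-catalysed Grignard opening of the epoxide (SN2 at the unsubstituted ring carbon); the carbinol stereocentre, the future C2, is not touched, so its configuration comes from 1.

Step 2
Reactants: 3 (R)-1-chloro-4-methylpent-4-en-2-ol; 4 lithium acetylide–ethylenediamine complex
Product: 6 (R)-2-methylhept-1-en-6-yn-4-ol, via (R)-2-(2-methylallyl)oxirane 5 (not isolated)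
Conditions: LiC≡CH·H2NCH2CH2NH2 (3 equiv), DMSO, 0 → 25 °C; then H2O
Reagents that add atoms: none
Why: The acetylide first closes the chlorohydrin to epoxide 5 (intramolecular Williamson reaction) and then opens 5 by SN2 at the terminal carbon (acetylide epoxide opening); no bond to the stereocentre is made or broken.

Step 3
Reactants: 6 (R)-2-methylhept-1-en-6-yn-4-ol
Product: 7 (R)-4-methoxy-2-methylhept-1-en-6-yne
Conditions: NaH (1.05 equiv), THF, 0 °C; MeI, 0 → 25 °C
Reagents that add atoms: iodomethane CI
Why: Williamson ether synthesis; one equivalent of NaH forms the alkoxide selectively over the acetylide, and the stereocentre is untouched.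

Step 4
Reactants: 7 (R)-4-methoxy-2-methylhept-1-en-6-yne; 8 methyl vinyl ketone
Product: 10 (5E,8R)-8-methoxy-6,10-dimethylundeca-5,10-dien-2-one, via E-alkenyl(dimethyl)alane 9 (not isolated)
Conditions: Me3Al (2 equiv), Cp2ZrCl2 (0.2 equiv), CH2Cl2, 0 → 25 °C; excess Me3Al evaporated; THF, CuBr·SMe2 (10 mol%), 8 (1.5 equiv, slow addition), −40 → −10 °C; then aq KNaC4H4O6 (potassium sodium tartrate)
Reagents that add atoms: trimethylaluminium C[Al](C)C
Why: Negishi zirconium-catalysed methylalumination adds Me and Al syn across the terminal alkyne with Me on the internal carbon, which sets the E geometry of C10=C5, and the copper-catalysed conjugate addition of the alkenyl group to 8 (aluminium-to-copper transmetalation, 1,4-addition) keeps that geometry.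

Step 5
Reactants: 10 (5E,8R)-8-methoxy-6,10-dimethylundeca-5,10-dien-2-one
Product: 12 (5E,8R)-8-methoxy-6,10-dimethylundeca-5,10-dien-1-yne, via enol diethyl phosphate 11 (not isolated)
Conditions: LiN(iPr)2 (1.05 equiv), THF, −78 °C; ClP(O)(OEt)2; then LiN(iPr)2 (2.3 equiv), −78 → 25 °C; H2O
Reagents that add atoms: diethyl chlorophosphate CCOP(=O)(Cl)OCC (its atoms stay in 11 only)
Why: Kinetic enolisation at the methyl group, O-phosphorylation and E2 elimination of the enol phosphate (Negishi conversion of a methyl ketone into a terminal alkyne); no stereo-element is involved.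

Step 6
Reactants: 12 (5E,8R)-8-methoxy-6,10-dimethylundeca-5,10-dien-1-yne; 13 ethylene oxide
Product: 16 (3E,7E,10R)-10-methoxy-4,8,12-trimethyltrideca-3,7,12-trien-1-ol, via E-alkenyl(dimethyl)alane 14 (not isolated), via lithium butyl(alkenyl)dimethylalanate 15 (not isolated)
Conditions: Me3Al (2 equiv), Cp2ZrCl2 (0.2 equiv), CH2Cl2, 25 °C; volatiles evaporated; THF/hexane, n-BuLi (1.0 equiv), 0 °C; 13 (3 equiv), 0 → 25 °C; then aq KNaC4H4O6
Reagents that add atoms: trimethylaluminium C[Al](C)C; n-butyllithium [Li]CCCC (butyl stays in 15 only)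
Why: A second Negishi methylalumination sets the E geometry of C8=C9, and the more nucleophilic alanate transfers its alkenyl group to ethylene oxide (SN2 epoxide opening) with retention of alkene geometry.

Step 7
Reactants: 16 (3E,7E,10R)-10-methoxy-4,8,12-trimethyltrideca-3,7,12-trien-1-ol
Product: 17 (4R,6E,10E)-13-chloro-4-methoxy-2,6,10-trimethyltrideca-1,6,10-triene
Conditions: PPh3, N-chlorosuccinimide (premixed), CH2Cl2, 0 → 25 °C
Reagents that add atoms: N-chlorosuccinimide O=C1CCC(=O)N1Cl
Why: Appel-type chlorination: chloride displaces the alkoxyphosphonium group by SN2 at the primary carbon, leaving the three alkenes and the ether untouched.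

Step 8 (key step)
Reactants: 17 (4R,6E,10E)-13-chloro-4-methoxy-2,6,10-trimethyltrideca-1,6,10-triene
Product: 18 (1R,4aR,7R,8aR)-1-(2-chloroethyl)-7-methoxy-5,5,8a-trimethyl-2-methylidenedecahydronaphthalene
Conditions: Co(tBu4-salen)Cl (3 mol%; trivalent cobalt; tBu4-salen = N,N′-bis(3,5-di-tert-butylsalicylidene)-1,2-cyclohexanediaminate), PhSiH3 (6 mol%), degassed benzene, 0.01 M, 22 °C, Ar; stopped when 17 is consumed
Reagents that add atoms: none
Why: Proposed new method: a cobalt hydride formed from the trivalent cobalt salen chloride and PhSiH3 transfers a hydrogen atom (MHAT) to the terminal CH2 of the only 1,1-disubstituted alkene to give the tertiary C4 radical, which closes ring A by 6-endo attack on C5 through a chair with the C2 methoxy group equatorial (this fixes C5), the tertiary C10 radical then closes ring B by a second chair-like 6-endo attack on C9 (trans fusion, axial C10 methyl, equatorial C9 side chain), and the tertiary C8 radical returns its least hindered β-hydrogen (from the C17 methyl) to divalent cobalt, regenerating the hydride and leaving the exocyclic methylene; the closest known reaction types are the cobalt salen/silane MHAT cycloisomerisation of dienes and the Cp2TiCl (trivalent titanium) radical bicyclisation of epoxypolyprenes, which runs through the same C10 and C8 tertiary radicals and also ends at the exocyclic alkene.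

Step 9
Reactants: 18 (1R,4aR,7R,8aR)-1-(2-chloroethyl)-7-methoxy-5,5,8a-trimethyl-2-methylidenedecahydronaphthalene; 19 propargyl alcohol
Product: 23 (2Z)-3-[(acetyloxy)methyl]-5-[(1R,4aR,7R,8aR)-7-methoxy-5,5,8a-trimethyl-2-methylidenedecahydronaphthalen-1-yl]pent-2-enoic acid, via alkylmagnesium chloride 20 (not isolated), via cyclic alkenylmagnesium alkoxide 21 (not isolated), via magnesium alkoxide carboxylate 22 (not isolated)
Conditions: Mg (I2-activated), THF, reflux; added to 19 (2 equiv, pre-treated with i-PrMgCl, 2 equiv) and CuI (20 mol%), THF, 0 → 25 °C; CO2 (1 atm), −20 → 25 °C; Ar purge; Ac2O (4 equiv), 0 °C; then cold 0.5 M HCl to pH 3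
Reagents that add atoms: carbon dioxide O=C=O; acetic anhydride CC(=O)OC(C)=O; magnesium [Mg] (stays in 20, 21, 22 only)
Why: Grignard formation and copper-catalysed anti-carbomagnesiation of the propargylic alkoxide (Duboudin–Jousseaume reaction) put the alkyl group on the internal alkyne carbon and magnesium on the terminal carbon cis to CH2O in a five-membered chelate, which fixes the Z geometry; carboxylation of the alkenyl–Mg bond retains it, and the magnesium alkoxide is acetylated by Ac2O far faster than the carboxylate, so the lactonisable hydroxy acid is never set free.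

**Compound list**
1 | (R)-epichlorohydrin | ClC[C@H]1CO1 | starting material
2 | isopropenylmagnesium bromide | C=C(C)[Mg]Br | starting material
3 | (R)-1-chloro-4-methylpent-4-en-2-ol | C=C(C)C[C@@H](O)CCl | intermediate
4 | lithium acetylide–ethylenediamine complex | [Li+].[C-]#C.NCCN | starting material
5 | (R)-2-(2-methylprop-2-en-1-yl)oxirane | C=C(C)C[C@@H]1CO1 | intermediate
6 | (R)-2-methylhept-1-en-6-yn-4-ol | C=C(C)C[C@@H](O)CC#C | intermediate
7 | (R)-4-methoxy-2-methylhept-1-en-6-yne | C=C(C)C[C@@H](OC)CC#C | intermediate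
8 | methyl vinyl ketone (but-3-en-2-one) | CC(=O)C=C | starting material
9 | dimethyl[(1E,4R)-4-methoxy-2,6-dimethylhepta-1,6-dien-1-yl]alumane | C=C(C)C[C@@H](OC)C/C(C)=C/[Al](C)C | intermediate
10 | (5E,8R)-8-methoxy-6,10-dimethylundeca-5,10-dien-2-one | C=C(C)C[C@@H](OC)C/C(C)=C/CCC(C)=O | intermediate
11 | diethyl (5E,8R)-8-methoxy-6,10-dimethylundeca-1,5,10-trien-2-yl phosphate | C=C(C)C[C@@H](OC)C/C(C)=C/CCC(=C)OP(=O)(OCC)OCC | intermediate
12 | (5E,8R)-8-methoxy-6,10-dimethylundeca-5,10-dien-1-yne | C=C(C)C[C@@H](OC)C/C(C)=C/CCC#C | intermediate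
13 | ethylene oxide | C1CO1 | starting material
14 | dimethyl[(1E,5E,8R)-8-methoxy-2,6,10-trimethylundeca-1,5,10-trien-1-yl]alumane | C=C(C)C[C@@H](OC)C/C(C)=C/CC/C(C)=C/[Al](C)C | intermediate
15 | lithium butyl(dimethyl)[(1E,5E,8R)-8-methoxy-2,6,10-trimethylundeca-1,5,10-trien-1-yl]alanuide | [Li+].C=C(C)C[C@@H](OC)C/C(C)=C/CC/C(C)=C/[Al-](C)(C)CCCC | intermediate
16 | (3E,7E,10R)-10-methoxy-4,8,12-trimethyltrideca-3,7,12-trien-1-ol | C=C(C)C[C@@H](OC)C/C(C)=C/CC/C(C)=C/CCO | intermediate
17 | (4R,6E,10E)-13-chloro-4-methoxy-2,6,10-trimethyltrideca-1,6,10-triene | C=C(C)C[C@@H](OC)C/C(C)=C/CC/C(C)=C/CCCl | intermediate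
18 | (1R,4aR,7R,8aR)-1-(2-chloroethyl)-7-methoxy-5,5,8a-trimethyl-2-methylidenedecahydronaphthalene | C=C1CC[C@@H]2C(C)(C)C[C@@H](OC)C[C@@]2(C)[C@@H]1CCCl | intermediate
19 | propargyl alcohol (prop-2-yn-1-ol) | C#CCO | starting material
20 | {2-[(1R,4aR,7R,8aR)-7-methoxy-5,5,8a-trimethyl-2-methylidenedecahydronaphthalen-1-yl]ethyl}magnesium chloride | C=C1CC[C@@H]2C(C)(C)C[C@@H](OC)C[C@@]2(C)[C@@H]1CC[Mg]Cl | intermediate
21 | 4-{2-[(1R,4aR,7R,8aR)-7-methoxy-5,5,8a-trimethyl-2-methylidenedecahydronaphthalen-1-yl]ethyl}-2,5-dihydro-1,2-oxamagnesole (Mg cis to CH2O) | C=C1CC[C@@H]2C(C)(C)C[C@@H](OC)C[C@@]2(C)[C@@H]1CCC3=C[Mg]OC3 | intermediate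
22 | magnesium (2Z)-5-[(1R,4aR,7R,8aR)-7-methoxy-5,5,8a-trimethyl-2-methylidenedecahydronaphthalen-1-yl]-3-(oxidomethyl)pent-2-enoate | [Mg+2].C=C1CC[C@@H]2C(C)(C)C[C@@H](OC)C[C@@]2(C)[C@@H]1CC/C(C[O-])=C/C(=O)[O-] | intermediate
23 | (2Z)-3-[(acetyloxy)methyl]-5-[(1R,4aR,7R,8aR)-7-methoxy-5,5,8a-trimethyl-2-methylidenedecahydronaphthalen-1-yl]pent-2-enoic acid | C=C1CC[C@@H]2C(C)(C)C[C@@H](OC)C[C@@]2(C)[C@@H]1CC/C(=C/C(=O)O)COC(C)=O | target

**Step count.** 9 steps in total; longest linear sequence 9 steps (fully linear).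

**Three steps most likely to fail**

Step 8. The 6-endo closures are slow compared with hydrogen return to cobalt, so 17 may only isomerise to its C3=C4 isomer, and the cobalt hydride may also move the exocyclic alkene of 18 into the ring. The fallback separates radical generation from the hydride; it sets out from 17 and comes back at 18. Mukaiyama hydration of the 1,1-disubstituted alkene of 17 (Co(acac)2, divalent cobalt, PhSiH3, O2, i-PrOH, 0 °C; O2 traps the radical before it can cyclise) gives the tertiary alcohol (4S,6E,10E)-13-chloro-4-methoxy-2,6,10-trimethyltrideca-6,10-dien-2-ol F1. Acylation with methyl chlorooxoacetate (Et3N, DMAP, CH2Cl2) gives the mixed oxalate methyl (4S,6E,10E)-13-chloro-4-methoxy-2,6,10-trimethyltrideca-6,10-dien-2-yl oxalate F2. Half-saponification with CsOH (1 equiv, THF/H2O) gives the caesium (4S,6E,10E)-13-chloro-4-methoxy-2,6,10-trimethyltrideca-6,10-dien-2-yl oxalate F3. Blue-light photoredox oxidation of F3 (Ir[dF(CF3)ppy]2(dtbbpy)PF6, 1 mol%) releases the same C4 radical by double decarboxylation. It bicyclises as in step 8, and the C8 radical is dehydrogenated at the C17 methyl by the cobaloxime Co(dmgH)2(py)Cl (5 mol%), giving 18 with no hydride source able to touch the product alkene.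

Step 9. The precious Grignard 20 may be consumed by deprotonating the terminal alkyne, and if acetylation does not outrun acyl activation of the carboxylate the butenolide forms instead. The fallback introduces the carboxyl carbon only after the acetate is in place; it sets out from 18 and comes back at 23. Magnesacycle 21 (made from 18 through 20 as in step 9) is quenched with I2 (THF, −30 °C) to give (2Z)-3-iodo-2-{2-[(1R,4aR,7R,8aR)-7-methoxy-5,5,8a-trimethyl-2-methylidenedecahydronaphthalen-1-yl]ethyl}prop-2-en-1-ol F4. Acetylation (Ac2O, pyridine, DMAP) gives (2Z)-3-iodo-2-{2-[(1R,4aR,7R,8aR)-7-methoxy-5,5,8a-trimethyl-2-methylidenedecahydronaphthalen-1-yl]ethyl}prop-2-en-1-yl acetate F5. Palladium-catalysed hydroxycarbonylation of F5 (PdCl2(PPh3)2, divalent palladium precatalyst, CO 1 atm, H2O, Et3N, THF, 25 °C) replaces iodine by CO2H with retention of alkene geometry and gives 23.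

Step 4. Methyl vinyl ketone can polymerise under the Lewis-acidic alane, and residual Me3Al can transfer methyl instead of the alkenyl group. The fallback replaces conjugate addition by cross-coupling; it sets out from 7 and comes back at 12, bypassing 10 and step 5. Alane 9 (from 7 as in step 4) is iodinated (I2, THF, −30 °C) to (1E,4R)-1-iodo-4-methoxy-2,6-dimethylhepta-1,6-diene F6. Negishi coupling of F6 with 4-(trimethylsilyl)but-3-yn-1-ylzinc bromide (Pd(PPh3)4, zerovalent palladium, THF, 25 °C) gives trimethyl[(5E,8R)-8-methoxy-6,10-dimethylundeca-5,10-dien-1-yn-1-yl]silane F7 with retention of the E geometry. Desilylation (K2CO3, MeOH) gives 12.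

**Further compounds**
F1 | step 8 | (4S,6E,10E)-13-chloro-4-methoxy-2,6,10-trimethyltrideca-6,10-dien-2-ol | CC(C)(O)C[C@@H](OC)C/C(C)=C/CC/C(C)=C/CCCl
F2 | step 8 | methyl (4S,6E,10E)-13-chloro-4-methoxy-2,6,10-trimethyltrideca-6,10-dien-2-yl oxalate | COC(=O)C(=O)OC(C)(C)C[C@@H](OC)C/C(C)=C/CC/C(C)=C/CCCl
F3 | step 8 | caesium (4S,6E,10E)-13-chloro-4-methoxy-2,6,10-trimethyltrideca-6,10-dien-2-yl oxalate | [Cs+].[O-]C(=O)C(=O)OC(C)(C)C[C@@H](OC)C/C(C)=C/CC/C(C)=C/CCCl
F4 | step 9 | (2Z)-3-iodo-2-{2-[(1R,4aR,7R,8aR)-7-methoxy-5,5,8a-trimethyl-2-methylidenedecahydronaphthalen-1-yl]ethyl}prop-2-en-1-ol | C=C1CC[C@@H]2C(C)(C)C[C@@H](OC)C[C@@]2(C)[C@@H]1CC/C(CO)=C/I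
F5 | step 9 | (2Z)-3-iodo-2-{2-[(1R,4aR,7R,8aR)-7-methoxy-5,5,8a-trimethyl-2-methylidenedecahydronaphthalen-1-yl]ethyl}prop-2-en-1-yl acetate | C=C1CC[C@@H]2C(C)(C)C[C@@H](OC)C[C@@]2(C)[C@@H]1CC/C(COC(C)=O)=C/I
F6 | step 4 | (1E,4R)-1-iodo-4-methoxy-2,6-dimethylhepta-1,6-diene | C=C(C)C[C@@H](OC)C/C(C)=C/I
F7 | step 4 | trimethyl[(5E,8R)-8-methoxy-6,10-dimethylundeca-5,10-dien-1-yn-1-yl]silane | C=C(C)C[C@@H](OC)C/C(C)=C/CCC#C[Si](C)(C)C
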